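The data are simulated with constants of no real substance; the scatter is artificial.

The free catalyst is single-handed and meets both substrates, charged as a racemate under held gas.

| setting | Tuesday's | Sunday's | flask |
|---|---|---|---|
| left-handed substrate | 0.013 M | 0.030 M | 0.020 M |
| right-handed substrate | 0.013 M | 0.030 M | 0.020 M |
| gas | 5.4 mM (held) | 5.4 mM (held) | 5.4 mM (held) |
| free catalyst | 38 µM | 38 µM | 38 µM |
| remark | run made earlier | run made earlier |  |
| time |  |  | 15 d |

- Tuesday's (time / d: left-handed substrate / %, left-handed product / %): 1.25: 10.4, 40.1; 4.00: 4.2, 46.1; 8.00: 4.1, 46.5; 10.0: 4.3, 44.5; 15.0: 3.6, 45.3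
- Sunday's (time / d: left-handed substrate / %, left-handed product / %): 1.25: 24.0, 25.5; 2.50: 9.9, 40.0; 4.00: 7.2, 43.5; 8.00: 5.9, 44.0; 15.0: 6.1, 44.2

(readings scatter by 0.5 percentage points)

- free catalyst is single-handed; left-handed substrate and right-handed substrate are mirror images of each other, charged as a racemate, each of them at the stated concentration
- the numbers in the tables scatter by 0.5 percentage points (one standard deviation)
- at the start none of the gas is in solution

1. part of the left-handed substrate and right-handed substrate together gone at 15 d
2. the left-handed product standing at 15 d, as a percentage of the left-handed substrate and right-handed substrate together charged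

In Tuesday's run left-handed substrate plus left-handed product stays near half of the charge, and in Sunday's run near half, so the product is that half less the left-handed substrate still standing. The flat readings of left-handed substrate average 4.05% in Tuesday's run, from 4.00 d, and 6.00% in Sunday's, from 8.00 d. I take the natural log of that half over the standing rest: 2.51 for Tuesday's run, 2.12 for Sunday's. Straight between them by loading, the asked flask gets 2.35. This is the depth D, the number of e-foldings of left-handed substrate before it stops. I assume a pseudo-first-order fall on a catalyst that gives out, so at fixed loading D goes with the catalyst charged. By my reckoning the asked flask then keeps 4.76% and makes 45.2% of left-handed product. The right-handed substrate was not among the readings, so I give no conversion.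

The forecast says 45.1% gone and 45.1% of product, that product a little below mine, and states: “I take the right-handed substrate as unconverted”.

The simulation gives 94.6% gone and 45.1% of product.

    gas ⇌ coupling partner, rate k1*(csat - [coupling partner]) (kL = 0.00640 min⁻¹)
    free catalyst + left-handed substrate ⇌ catalyst intermediate A (K = 12.0 M⁻¹, k = 1100 M⁻¹ min⁻¹)
    coupling partner → decomposed reagent (k = 3.20 × 10⁻⁴ min⁻¹)
    free catalyst → spent catalyst (k = 9.30 × 10⁻⁴ min⁻¹)
    coupling partner + catalyst intermediate B → free catalyst + right-handed product (k = 810 M⁻¹ min⁻¹)
    coupling partner + catalyst intermediate A → free catalyst + left-handed product (k = 1700 M⁻¹ min⁻¹)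
    free catalyst + right-handed substrate ⇌ catalyst intermediate B (K = 58.0 M⁻¹, k = 810 M⁻¹ min⁻¹)

The two part on the right-handed substrate: at 15.0 d the asked flask holds 0.442% of it and 49.6% of right-handed product. Its left-handed substrate stands at 4.93%, a depth of 2.32, with spent catalyst at 100%. The neighbouring flask is charged with 9.5 × 10⁻⁵ M of free catalyst, its other charges and time as in the asked flask, so my D scales to 5.88 and my estimate of its left-handed substrate to 0.140%. At 15.0 d that neighbouring flask holds 0.333% of left-handed substrate and 49.7% of left-handed product.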